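A direct plan would condense 2'-hydroxy-3',4'-dimethoxyacetophenone A1 with 2-methoxybenzaldehyde A2 to the chalcone A3, close ring C by alkaline hydrogen peroxide oxidation to the flavonol A4, methylate the 3-OH to the tetramethoxyflavone A5, and finally oxygenate C5 by carbonyl-directed C–H borylation to the boronate A6 followed by oxidation.
Its weakest steps would be:
- the late C5–H oxygenation, because this directed borylation is not established on a chromone, the unhindered C–H bonds of ring B and C6–H would compete, and the product is a 4-methoxyphenol that would over-oxidise to the 5,8-quinone;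
- the peroxide ring closure, because epoxide, aurone and degradation channels of the electron-rich chalcone and flavonol would erode it.

The route would cut ring A, not ring C, at C8–C8a and C4a–C5. The unit C5–C6(H)–C7(OMe)–C8(OMe) maps onto the four carbons of a methoxycyclobutenone from methyl semisquarate, and C4a=C8a onto the C5=C6 bond of a preformed 2-aryl-3-methoxy-4-pyranone (rings C and B). Heating the 4-methoxy-4-(pyranonyl)cyclobutenone would open it to a dienylketene that closes onto the pyranone and aromatises: one operation builds the benzo ring with 6-H, 7-OMe, 8-OMe and a free 5-OH that comes from the ketene carbonyl. No C–H oxygenation of a finished flavone and no peroxide cyclisation remain, and the 5-OH never has to be told apart from a methyl ether.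

Key step: step 5

Remark: the target and the bonds of its ring system are numbered as a flavone, intermediates by their own rings; compounds 1, 3 and 6 are taken as commercial.

Step 1
Reactants: 1 3-hydroxy-4H-pyran-4-one (pyromeconic acid)
Product: 2 3-methoxy-4H-pyran-4-one
Conditions: MeI (1.5 equiv), K2CO3 (1.5 equiv), acetone, 50 °C, 6 h
Reagents that add atoms: iodomethane, CI
Why: Williamson O-methylation (SN2 on MeI) of the only acidic proton, the enolic 3-OH, which puts the future 3-OMe of the flavone in place at the outset; no stereocentre is formed.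

Step 2
Reactants: 2 3-methoxy-4H-pyran-4-one; 3 1-iodo-2-methoxybenzene (2-iodoanisole)
Product: 5 3-methoxy-2-(2-methoxyphenyl)-4H-pyran-4-one, via 2-pyranonylzinc chloride 4 (not isolated)
Conditions: TMPZnCl·LiCl (TMP = 2,2,6,6-tetramethylpiperidide, 1.2 equiv), THF, 25 °C, 1 h; then 3 (1.1 equiv), Pd(PPh3)4 (3 mol %), 50 °C, 8 h
Reagents that add atoms: none
Why: C–H zincation with the hindered amide base should take C2–H, the most acidic ring C–H because it is flanked by the ring oxygen and by the metal-coordinating 3-OMe group (the reaction type known for C2 of chromones), and Negishi coupling (oxidative addition of zerovalent palladium to 3, transmetalation from 4, reductive elimination) forms the C2–aryl bond; no stereocentre is formed.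

Step 3
Reactants: 6 3,4-dimethoxycyclobut-3-ene-1,2-dione (dimethyl squarate)
Product: 8 3-methoxycyclobut-3-ene-1,2-dione (methyl semisquarate), via hydroxycyclobutenone 7 (not isolated)
Conditions: LiAlH(OtBu)3 (1.05 equiv), THF, −78 °C, 1 h; aqueous work-up; crude 7, 12 M HCl (1.5 equiv), CH2Cl2, rt, 30 min
Reagents that add atoms: water (of the aqueous HCl), O
Why: Mono-1,2-reduction of the symmetrical vinylogous diester by the bulky hydride gives 7, and acid ionises its allylic OH with help from the C2 methoxy group to a vinylogous oxocarbenium ion that takes up water at C2 and loses methanol (the hydride-then-acid route from squarate esters to semisquarates); the stereocentre of racemic 7 is lost.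

Step 4
Reactants: 5 3-methoxy-2-(2-methoxyphenyl)-4H-pyran-4-one; 8 3-methoxycyclobut-3-ene-1,2-dione
Product: 11 6-(1,2-dimethoxy-4-oxocyclobut-2-en-1-yl)-3-methoxy-2-(2-methoxyphenyl)-4H-pyran-4-one, via 6-lithiopyranone 9 (not isolated), via lithium alkoxide 10 (not isolated)
Conditions: LiTMP (lithium 2,2,6,6-tetramethylpiperidide, 1.1 equiv), THF, −78 °C, 20 min; cannula into 8 (1.2 equiv), THF, −78 °C, 30 min; MeOTf (1.5 equiv), −78 to −30 °C, 1 h; Et3N, then sat. NaHCO3
Reagents that add atoms: methyl trifluoromethanesulfonate, COS(=O)(=O)C(F)(F)F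
Why: Amide-base C–H lithiation at C6, the only remaining C–H next to the ring oxygen, gives 9, whose 1,2-addition to 8 should take the ketone-type carbonyl next to the methoxy-bearing carbon and not the deactivated vinylogous-ester carbonyl (as in organolithium additions to 3-alkoxycyclobutenediones), which forms the future C8–C8a bond, and low-temperature O-methylation of alkoxide 10 fixes the future 8-OMe; the quaternary stereocentre arises as a racemate and is erased in step 5.

Step 5
Reactants: 11 6-(1,2-dimethoxy-4-oxocyclobut-2-en-1-yl)-3-methoxy-2-(2-methoxyphenyl)-4H-pyran-4-one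
Product: 14 5-hydroxy-3,7,8-trimethoxy-2-(2-methoxyphenyl)-4H-chromen-4-one, via dienylketene 12 (not isolated), via dienone tautomer 13 (not isolated)
Conditions: toluene (0.02 M, degassed), 110 °C, 3 h, argon
Reagents that add atoms: none
Why: Thermal conrotatory four-electron ring opening of the cyclobutenone (cleavage of its C1–C4 bond) should give the (Z)-dienylketene 12, in which the donor 4-OMe has rotated outward and the pyranonyl group inward, next to the ketene. Disrotatory six-electron electrocyclisation of the ketene C=C, the dimethoxy-substituted C=C and the pyranone C5=C6 bond then forms the C4a–C5 bond and closes the six-membered carbocycle (ring A) to dienone 13, whose C4a–H, flanked by two carbonyl groups, moves to oxygen to give the aromatic 5-hydroxyflavone 14. The closest known reaction type is the thermal ring expansion of 4-aryl-, 4-heteroaryl- and 4-alkenyl-4-alkoxycyclobutenones to phenols and hydroquinone monoethers (Moore rearrangement); here the alkenyl partner is the C5=C6 bond of a 4-pyranone, which has little aromatic stabilisation to lose. The step needs torquoselectivity, secured by the alkoxy donor at C4 of the cyclobutenone, and closure at carbon, secured because C5 is the only hydrogen-bearing neighbour of C6 and no free OH is present to add to the ketene. The stereocentre of 11 and the transient one at C4a of 13 are destroyed, so no stereocontrol is needed, and 6-H, 7-OMe, 8-OMe and the free, hydrogen-bonded 5-OH are placed without ambiguity.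

## Compound list
1 | 3-hydroxy-4H-pyran-4-one (pyromeconic acid) | O=c1ccocc1O | starting material
2 | 3-methoxy-4H-pyran-4-one | COc1coccc1=O | intermediate
3 | 1-iodo-2-methoxybenzene (2-iodoanisole) | COc1ccccc1I | starting material
4 | chloro(3-methoxy-4-oxo-4H-pyran-2-yl)zinc (LiCl complex) | COc1c([Zn]Cl)occc1=O | intermediate
5 | 3-methoxy-2-(2-methoxyphenyl)-4H-pyran-4-one | COc1ccccc1-c1occc(=O)c1OC | intermediate
6 | 3,4-dimethoxycyclobut-3-ene-1,2-dione (dimethyl squarate) | COC1=C(OC)C(=O)C1=O | starting material
7 | 4-hydroxy-2,3-dimethoxycyclobut-2-en-1-one (racemic) | COC1=C(OC)C(=O)C1O | intermediate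
8 | 3-methoxycyclobut-3-ene-1,2-dione (methyl semisquarate) | COC1=CC(=O)C1=O | intermediate
9 | [5-methoxy-6-(2-methoxyphenyl)-4-oxo-4H-pyran-2-yl]lithium | [Li]c1cc(=O)c(OC)c(-c2ccccc2OC)o1 | intermediate
10 | lithium 2-methoxy-1-[5-methoxy-6-(2-methoxyphenyl)-4-oxo-4H-pyran-2-yl]-4-oxocyclobut-2-en-1-olate (racemic) | [Li+].[O-]C1(c2cc(=O)c(OC)c(-c3ccccc3OC)o2)C(OC)=CC1=O | intermediate
11 | 6-(1,2-dimethoxy-4-oxocyclobut-2-en-1-yl)-3-methoxy-2-(2-methoxyphenyl)-4H-pyran-4-one (racemic) | COc1ccccc1-c1oc(C2(OC)C(OC)=CC2=O)cc(=O)c1OC | intermediate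
12 | 6-[(1Z)-1,2-dimethoxy-4-oxobuta-1,3-dien-1-yl]-3-methoxy-2-(2-methoxyphenyl)-4H-pyran-4-one | COc1ccccc1-c1oc(/C(OC)=C(OC)\C=C=O)cc(=O)c1OC | intermediate
13 | 3,7,8-trimethoxy-2-(2-methoxyphenyl)-4aH-chromene-4,5-dione (racemic) | COc1ccccc1C1=C(OC)C(=O)C2C(=O)C=C(OC)C(OC)=C2O1 | intermediate
14 | 5-hydroxy-3,7,8-trimethoxy-2-(2-methoxyphenyl)-4H-chromen-4-one (5-hydroxy-3,7,8,2'-tetramethoxyflavone, achiral) | COc1ccccc1-c1oc2c(OC)c(OC)cc(O)c2c(=O)c1OC | target

Total step count: 5. Longest linear sequence: 4 steps (steps 1, 2, 4, 5); step 3 is a one-step branch.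

Steps most likely to fail:

Step 4. The deprotonation may not stay at C6–H, the C6-lithio species may add to unreacted 5 before it meets 8, or alkoxide 10 may ring-open before it is methylated. The fallback would set out from 5 and return at 11. Zincation with TMPZnCl·LiCl, the milder base of step 2, would give chloro[5-methoxy-6-(2-methoxyphenyl)-4-oxo-4H-pyran-2-yl]zinc F1, and iodolysis with I2 would give 6-iodo-3-methoxy-2-(2-methoxyphenyl)-4H-pyran-4-one F2. Iodine–magnesium exchange (iPrMgCl·LiCl, THF, −40 °C) would then generate chloro[5-methoxy-6-(2-methoxyphenyl)-4-oxo-4H-pyran-2-yl]magnesium F3 in the absence of amide base and of 5. Its addition to 8 and NH4Cl work-up would give the racemic carbinol 6-(1-hydroxy-2-methoxy-4-oxocyclobut-2-en-1-yl)-3-methoxy-2-(2-methoxyphenyl)-4H-pyran-4-one F4, and neutral O-methylation (MeI, Ag2O, MeCN, rt) would lead to 11.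

Step 5. Ketene 12 may be consumed by dimerisation or by adventitious nucleophiles faster than it closes onto C5 of the pyranone. The fallback would set out from 11 and return at 14, replacing the pericyclic closure by a polar acylation. Heating 11 in toluene that contains methanol would trap 12 as methyl (3Z)-3,4-dimethoxy-4-[5-methoxy-6-(2-methoxyphenyl)-4-oxo-4H-pyran-2-yl]but-3-enoate F5. Saponification (LiOH, THF/H2O, 0 °C) would give (3Z)-3,4-dimethoxy-4-[5-methoxy-6-(2-methoxyphenyl)-4-oxo-4H-pyran-2-yl]but-3-enoic acid F6. Treatment with (CF3CO)2O in CH2Cl2 would form the mixed anhydride, and intramolecular Friedel–Crafts acylation at the nucleophilic C5 of the pyranone (α to C4=O, β to the ring oxygen), enolisation and NaHCO3 work-up would return at 14.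

Step 2. Zincation may not discriminate fully between C2–H and C6–H, both next to the ring oxygen, and the coupling of two ortho-substituted partners may be slow. The fallback would set out from 1 and return at 5, with the polarity of the coupling reversed. Bromination of 1 with NBS (MeCN, 0 °C), directed ortho to the enolic OH, would give 2-bromo-3-hydroxy-4H-pyran-4-one F7, and O-methylation (MeI, K2CO3, acetone) would give 2-bromo-3-methoxy-4H-pyran-4-one F8. Suzuki–Miyaura coupling of F8 with commercial (2-methoxyphenyl)boronic acid (Pd(PPh3)4, K2CO3, 1,4-dioxane/H2O, 85 °C) would return at 5.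

## Further compounds
F1 | step 4 | chloro[5-methoxy-6-(2-methoxyphenyl)-4-oxo-4H-pyran-2-yl]zinc | COc1ccccc1-c1oc([Zn]Cl)cc(=O)c1OC
F2 | step 4 | 6-iodo-3-methoxy-2-(2-methoxyphenyl)-4H-pyran-4-one | COc1ccccc1-c1oc(I)cc(=O)c1OC
F3 | step 4 | chloro[5-methoxy-6-(2-methoxyphenyl)-4-oxo-4H-pyran-2-yl]magnesium | COc1ccccc1-c1oc([Mg]Cl)cc(=O)c1OC
F4 | step 4 | 6-(1-hydroxy-2-methoxy-4-oxocyclobut-2-en-1-yl)-3-methoxy-2-(2-methoxyphenyl)-4H-pyran-4-one (racemic) | COc1ccccc1-c1oc(C2(O)C(OC)=CC2=O)cc(=O)c1OC
F5 | step 5 | methyl (3Z)-3,4-dimethoxy-4-[5-methoxy-6-(2-methoxyphenyl)-4-oxo-4H-pyran-2-yl]but-3-enoate | COC(=O)C/C(OC)=C(OC)\c1cc(=O)c(OC)c(-c2ccccc2OC)o1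
F6 | step 5 | (3Z)-3,4-dimethoxy-4-[5-methoxy-6-(2-methoxyphenyl)-4-oxo-4H-pyran-2-yl]but-3-enoic acid | OC(=O)C/C(OC)=C(OC)\c1cc(=O)c(OC)c(-c2ccccc2OC)o1
F7 | step 2 | 2-bromo-3-hydroxy-4H-pyran-4-one | O=c1ccoc(Br)c1O
F8 | step 2 | 2-bromo-3-methoxy-4H-pyran-4-one | COc1c(Br)occc1=O
A1 | direct plan | 1-(2-hydroxy-3,4-dimethoxyphenyl)ethan-1-one | CC(=O)c1ccc(OC)c(OC)c1O
A2 | direct plan | 2-methoxybenzaldehyde | COc1ccccc1C=O
A3 | direct plan | (E)-1-(2-hydroxy-3,4-dimethoxyphenyl)-3-(2-methoxyphenyl)prop-2-en-1-one | COc1ccccc1/C=C/C(=O)c1ccc(OC)c(OC)c1O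
A4 | direct plan | 3-hydroxy-7,8-dimethoxy-2-(2-methoxyphenyl)-4H-chromen-4-one | COc1ccccc1-c1oc2c(OC)c(OC)ccc2c(=O)c1O
A5 | direct plan | 3,7,8-trimethoxy-2-(2-methoxyphenyl)-4H-chromen-4-one | COc1ccccc1-c1oc2c(OC)c(OC)ccc2c(=O)c1OC
A6 | direct plan | 3,7,8-trimethoxy-2-(2-methoxyphenyl)-5-(4,4,5,5-tetramethyl-1,3,2-dioxaborolan-2-yl)-4H-chromen-4-one | COc1ccccc1-c1oc2c(OC)c(OC)cc(B3OC(C)(C)C(C)(C)O3)c2c(=O)c1OC
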